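The route rests on cutting two olefins that each sit next to a dimethyl-substituted carbon: the C3=C4 double bond of the pyran ring of the 2H-chromene and the trisubstituted olefin of the prenyl group on C7 of the benzene ring. One ruthenium-carbene operation first closes the pyran ring between a vinyl group on C4a and a 1,1-dimethylallyl ether on O1, then converts a C7 allyl group into prenyl with 2-methylbut-2-ene. The substrate is a pentasubstituted benzene carrying, in sequence, vinyl, tertiary allyl ether, methoxymethyl (MOM) ether, allyl and an ethyl propanoate chain. The resorcinol ketone is attached afterwards through a Weinreb amide, and one acid treatment removes all three MOM groups.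

Key step: step 9

Remark: the target has no stereocentre and its C3=C4 olefin is cis by ring constraint, so no stereocontrol is needed. The bicycle is numbered as a chromene (O1, C2, C3, C4, C4a, C5 to C8, C8a). The bromine is bought in place (5-bromo-o-vanillin), so its position does not depend on a regioselective bromination.

Step 1
Reactants: 1 5-bromo-2-hydroxy-3-methoxybenzaldehyde
Product: 2 5-bromo-2,3-dihydroxybenzaldehyde
Conditions: BBr3 (2.5 equiv), CH2Cl2, −78 °C to rt; then H2O
Reagents that add atoms: none
Why: Lewis-acid demethylation of an aryl methyl ether with BBr3 (bromide attacks the O-methyl group of the boron-complexed ether) is routine for catechol aldehydes and should leave the aryl bromide and the formyl group untouched.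

Step 2
Reactants: 2 5-bromo-2,3-dihydroxybenzaldehyde; 3 3-bromoprop-1-ene (allyl bromide)
Product: 4 5-bromo-2-hydroxy-3-(prop-2-en-1-yloxy)benzaldehyde
Conditions: NaH (2.2 equiv), DMSO, rt; then 3 (1.0 equiv), rt
Reagents that add atoms: none
Why: Williamson etherification after double deprotonation: the 2-oxygen is held by conjugation and chelation to the formyl group, so the single equivalent of allyl bromide should go to the more nucleophilic 3-oxygen.

Step 3
Reactants: 4 5-bromo-2-hydroxy-3-(prop-2-en-1-yloxy)benzaldehyde
Product: 5 5-bromo-2,3-dihydroxy-4-(prop-2-en-1-yl)benzaldehyde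
Conditions: 1,2-dichlorobenzene, 180 °C, argon
Reagents that add atoms: none
Why: aromatic Claisen rearrangement (concerted [3,3] shift, then tautomerisation): of the two positions ortho to the ether oxygen only C4 bears hydrogen, so the allyl group should land between the 3-oxygen and the bromine.

Step 4
Reactants: 5 5-bromo-2,3-dihydroxy-4-(prop-2-en-1-yl)benzaldehyde
Product: 6 5-bromo-2-hydroxy-3-(methoxymethoxy)-4-(prop-2-en-1-yl)benzaldehyde
Conditions: NaH (2.2 equiv), DMF, 0 °C; then MOMCl (1.05 equiv), 0 °C
Reagents that add atoms: chloromethyl methyl ether (MOMCl), COCCl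
Why: O-alkylation (acetal formation) under the same double-deprotonation logic as step 2: the formyl-chelated 2-phenoxide is the weaker nucleophile, so one equivalent of MOMCl should cap the 3-oxygen and leave the 2-hydroxyl free for step 6.

Step 5
Reactants: 6 5-bromo-2-hydroxy-3-(methoxymethoxy)-4-(prop-2-en-1-yl)benzaldehyde; 7 (3-ethoxy-3-oxopropyl)zinc bromide (commercial THF solution)
Product: 8 ethyl 3-[5-formyl-4-hydroxy-3-(methoxymethoxy)-2-(prop-2-en-1-yl)phenyl]propanoate
Conditions: Pd(OAc)2 (3 mol%), SPhos (6 mol%), 7 (2.5 equiv, slow addition), THF, 25 to 45 °C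
Reagents that add atoms: none
Why: Negishi coupling (oxidative addition of zerovalent palladium into the C–Br bond, transmetallation from zinc, reductive elimination): alkylzinc halides coexist with an aldehyde and, with slow addition under Pd/SPhos catalysis, with a free phenol, and the bulky electron-rich phosphine favours reductive elimination over β-hydride loss.

Step 6
Reactants: 8 ethyl 3-[5-formyl-4-hydroxy-3-(methoxymethoxy)-2-(prop-2-en-1-yl)phenyl]propanoate; 9 3-chloro-3-methylbut-1-yne
Product: 10 ethyl 3-[5-formyl-3-(methoxymethoxy)-4-(2-methylbut-3-yn-2-yloxy)-2-(prop-2-en-1-yl)phenyl]propanoate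
Conditions: 9 (2 equiv), DBU (2.2 equiv), CuCl2 (1 mol%), MeCN, 0 °C to rt
Reagents that add atoms: none
Why: copper-catalysed O-propargylation of a phenol with a tertiary propargylic chloride (the phenoxide captures a copper-bound propargyl/allenyl electrophile at the tertiary carbon), a reaction that tolerates electron-poor and ortho-flanked phenols and leaves the MOM ether, ester and aldehyde alone at this temperature.

Step 7
Reactants: 10 ethyl 3-[5-formyl-3-(methoxymethoxy)-4-(2-methylbut-3-yn-2-yloxy)-2-(prop-2-en-1-yl)phenyl]propanoate
Product: 11 ethyl 3-[5-formyl-3-(methoxymethoxy)-4-(2-methylbut-3-en-2-yloxy)-2-(prop-2-en-1-yl)phenyl]propanoate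
Conditions: H2 (1 atm), Pd/CaCO3 poisoned with Pb(OAc)2 (Lindlar catalyst), quinoline, EtOAc, rt, stopped after one equivalent of H2
Reagents that add atoms: none
Why: Lindlar semihydrogenation: the terminal alkyne binds to the poisoned palladium surface far more strongly than an alkene, so it should be reduced to the 1,1-dimethylallyl ether before the allyl group or the aldehyde is touched.

Step 8
Reactants: 11 ethyl 3-[5-formyl-3-(methoxymethoxy)-4-(2-methylbut-3-en-2-yloxy)-2-(prop-2-en-1-yl)phenyl]propanoate
Product: 12 ethyl 3-[5-ethenyl-3-(methoxymethoxy)-4-(2-methylbut-3-en-2-yloxy)-2-(prop-2-en-1-yl)phenyl]propanoate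
Conditions: Ph3PCH3Br (1.3 equiv), KOtBu (1.2 equiv), THF, 0 °C; then 11, 0 °C to rt
Reagents that add atoms: methyltriphenylphosphonium bromide, C[P+](c1ccccc1)(c1ccccc1)c1ccccc1.[Br-]
Why: Wittig methylenation: the non-stabilised ylide should add to the aldehyde much faster than to the ethyl ester, and keeping the base below the phosphonium salt leaves no free alkoxide to move the allyl double bond.

Step 9
Reactants: 12 ethyl 3-[5-ethenyl-3-(methoxymethoxy)-4-(2-methylbut-3-en-2-yloxy)-2-(prop-2-en-1-yl)phenyl]propanoate; 13 2-methylbut-2-ene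
Product: 15 ethyl 3-[8-(methoxymethoxy)-2,2-dimethyl-7-(3-methylbut-2-en-1-yl)-2H-chromen-6-yl]propanoate, via 7-allyl-2H-chromene ester 14 (not isolated)
Conditions: (H2IMes)(PCy3)Cl2Ru=CHPh (second-generation Grubbs catalyst, 5 mol%), 1,4-benzoquinone (10 mol%), CH2Cl2 (0.005 M), 40 °C; then 13 (equal volume) and more catalyst (3 mol%), 35 °C, sealed
Reagents that add atoms: none
Why: The ruthenium benzylidene exchanges onto the vinyl group on C4a, the resulting aryl-substituted alkylidene adds [2+2] to the olefin of the neighbouring 1,1-dimethylallyl ether, and cycloreversion of the ruthenacyclobutane releases the C3=C4 double bond with loss of ethene; once 14 has formed, added 2-methylbut-2-ene exchanges the terminal CH2 of the C7 allyl group for an isopropylidene unit through the same metallacycle sequence, with propene as co-product. The closest known reactions are ring-closing metathesis of 2-vinylaryl allyl ethers to 2H-chromenes and cross metathesis of allylarenes with 2-methylbut-2-ene to prenylarenes. The pyran ring is closed as a six-membered ring by intramolecular metathesis of two terminal alkenes, the gem-dimethyl group on C2 favouring the folded conformer and the ring size enforcing the cis olefin. No stereocentre is created. The step needs order and site selectivity: high dilution and late addition of 2-methylbut-2-ene let the ring close before the vinyl group can be capped or dimerised, the allyl group is then the only unhindered terminal olefin left, and the two product olefins are too hindered to re-enter the cycle, while any crotyl by-product from ethylidene transfer stays reactive and should be recycled to prenyl by the excess alkene; benzoquinone suppresses ruthenium hydride migration of the allyl double bond.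

Step 10
Reactants: 15 ethyl 3-[8-(methoxymethoxy)-2,2-dimethyl-7-(3-methylbut-2-en-1-yl)-2H-chromen-6-yl]propanoate
Product: 16 N-methoxy-3-[8-(methoxymethoxy)-2,2-dimethyl-7-(3-methylbut-2-en-1-yl)-2H-chromen-6-yl]-N-methylpropanamide
Conditions: MeNHOMe·HCl (2 equiv), iPrMgCl (4 equiv), THF, −20 to 0 °C
Reagents that add atoms: N,O-dimethylhydroxylamine hydrochloride, CNOC.Cl
Why: acyl substitution of the ethyl ester by the chloromagnesium amide generated in the flask (Weinreb amide formation), which should stop at the amide and not affect the chromene, prenyl or MOM groups at this temperature.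

Step 11
Reactants: 17 4-bromobenzene-1,3-diol
Product: 18 1-bromo-2,4-bis(methoxymethoxy)benzene
Conditions: MOMCl (2.5 equiv), iPr2NEt (3 equiv), CH2Cl2, 0 °C to rt
Reagents that add atoms: chloromethyl methyl ether (MOMCl), COCCl
Why: O-alkylation of both phenols with the reactive chloromethyl ether (acetal formation); MOM is chosen because it tolerates and coordinatively stabilises the neighbouring aryllithium of step 12.

Step 12
Reactants: 18 1-bromo-2,4-bis(methoxymethoxy)benzene; 16 N-methoxy-3-[8-(methoxymethoxy)-2,2-dimethyl-7-(3-methylbut-2-en-1-yl)-2H-chromen-6-yl]-N-methylpropanamide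
Product: 20 1-[2,4-bis(methoxymethoxy)phenyl]-3-[8-(methoxymethoxy)-2,2-dimethyl-7-(3-methylbut-2-en-1-yl)-2H-chromen-6-yl]propan-1-one, via 2,4-bis(methoxymethoxy)phenyllithium 19 (not isolated)
Conditions: 18 (1.5 equiv), n-BuLi (1.45 equiv), THF, −78 °C; then 16, −78 to −20 °C; aq NH4Cl
Reagents that add atoms: none
Why: bromine–lithium exchange followed by Weinreb ketone synthesis: the aryllithium should add only once because the metal-chelated addition product does not release the ketone until the aqueous quench, and the slight deficit of n-BuLi leaves no butyllithium to compete.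

Step 13
Reactants: 20 1-[2,4-bis(methoxymethoxy)phenyl]-3-[8-(methoxymethoxy)-2,2-dimethyl-7-(3-methylbut-2-en-1-yl)-2H-chromen-6-yl]propan-1-one
Product: 21 1-(2,4-dihydroxyphenyl)-3-[8-hydroxy-2,2-dimethyl-7-(3-methylbut-2-en-1-yl)-2H-chromen-6-yl]propan-1-one
Conditions: 3 M aq HCl, MeOH, rt to 40 °C, monitored; NaHCO3 quench
Reagents that add atoms: none
Why: acid-catalysed acetal cleavage (transacetalisation to dimethoxymethane) should remove all three MOM ethers, the one ortho to the ketone fastest, under conditions mild enough that the ortho-prenyl phenol does not cyclise and the chromene olefin is not hydrated.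

Compound list
1 | 5-bromo-2-hydroxy-3-methoxybenzaldehyde | COc1cc(Br)cc(C=O)c1O | starting material
2 | 5-bromo-2,3-dihydroxybenzaldehyde | O=Cc1cc(Br)cc(O)c1O | intermediate
3 | 3-bromoprop-1-ene (allyl bromide) | C=CCBr | starting material
4 | 5-bromo-2-hydroxy-3-(prop-2-en-1-yloxy)benzaldehyde | O=Cc1cc(Br)cc(OCC=C)c1O | intermediate
5 | 5-bromo-2,3-dihydroxy-4-(prop-2-en-1-yl)benzaldehyde | O=Cc1cc(Br)c(CC=C)c(O)c1O | intermediate
6 | 5-bromo-2-hydroxy-3-(methoxymethoxy)-4-(prop-2-en-1-yl)benzaldehyde | O=Cc1cc(Br)c(CC=C)c(OCOC)c1O | intermediate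
7 | (3-ethoxy-3-oxopropyl)zinc bromide | CCOC(=O)CC[Zn]Br | starting material
8 | ethyl 3-[5-formyl-4-hydroxy-3-(methoxymethoxy)-2-(prop-2-en-1-yl)phenyl]propanoate | C=CCc1c(CCC(=O)OCC)cc(C=O)c(O)c1OCOC | intermediate
9 | 3-chloro-3-methylbut-1-yne | C#CC(C)(C)Cl | starting material
10 | ethyl 3-[5-formyl-3-(methoxymethoxy)-4-(2-methylbut-3-yn-2-yloxy)-2-(prop-2-en-1-yl)phenyl]propanoate | C=CCc1c(CCC(=O)OCC)cc(C=O)c(OC(C)(C)C#C)c1OCOC | intermediate
11 | ethyl 3-[5-formyl-3-(methoxymethoxy)-4-(2-methylbut-3-en-2-yloxy)-2-(prop-2-en-1-yl)phenyl]propanoate | C=CCc1c(CCC(=O)OCC)cc(C=O)c(OC(C)(C)C=C)c1OCOC | intermediate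
12 | ethyl 3-[5-ethenyl-3-(methoxymethoxy)-4-(2-methylbut-3-en-2-yloxy)-2-(prop-2-en-1-yl)phenyl]propanoate | C=CCc1c(CCC(=O)OCC)cc(C=C)c(OC(C)(C)C=C)c1OCOC | intermediate
13 | 2-methylbut-2-ene | CC=C(C)C | starting material
14 | ethyl 3-[8-(methoxymethoxy)-2,2-dimethyl-7-(prop-2-en-1-yl)-2H-chromen-6-yl]propanoate | C=CCc1c(CCC(=O)OCC)cc2C=CC(C)(C)Oc2c1OCOC | intermediate
15 | ethyl 3-[8-(methoxymethoxy)-2,2-dimethyl-7-(3-methylbut-2-en-1-yl)-2H-chromen-6-yl]propanoate | CC(C)=CCc1c(CCC(=O)OCC)cc2C=CC(C)(C)Oc2c1OCOC | intermediate
16 | N-methoxy-3-[8-(methoxymethoxy)-2,2-dimethyl-7-(3-methylbut-2-en-1-yl)-2H-chromen-6-yl]-N-methylpropanamide | CC(C)=CCc1c(CCC(=O)N(C)OC)cc2C=CC(C)(C)Oc2c1OCOC | intermediate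
17 | 4-bromobenzene-1,3-diol | Oc1ccc(Br)c(O)c1 | starting material
18 | 1-bromo-2,4-bis(methoxymethoxy)benzene | COCOc1ccc(Br)c(OCOC)c1 | intermediate
19 | [2,4-bis(methoxymethoxy)phenyl]lithium | [Li]c1ccc(OCOC)cc1OCOC | intermediate
20 | 1-[2,4-bis(methoxymethoxy)phenyl]-3-[8-(methoxymethoxy)-2,2-dimethyl-7-(3-methylbut-2-en-1-yl)-2H-chromen-6-yl]propan-1-one | CC(C)=CCc1c(CCC(=O)c2ccc(OCOC)cc2OCOC)cc2C=CC(C)(C)Oc2c1OCOC | intermediate
21 | 1-(2,4-dihydroxyphenyl)-3-[8-hydroxy-2,2-dimethyl-7-(3-methylbut-2-en-1-yl)-2H-chromen-6-yl]propan-1-one | CC(C)=CCc1c(CCC(=O)c2ccc(O)cc2O)cc2c(c1O)OC(C)(C)C=C2 | target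

Total step count: 13. Longest linear sequence: 12 steps (steps 1 to 10, then 12 and 13, from compound 1); step 11 is a one-step side branch.

Steps most likely to fail

Step 9. Ring closure may be outrun by intermolecular metathesis at the allyl group or by capping of the vinyl group. The allyl double bond may migrate into conjugation under ruthenium hydride, and ethylidene rather than isopropylidene transfer may persist. The fallback separates the two metatheses and makes the prenyl group before the vinyl group exists. It sets out from 11: cross metathesis with 13 using (H2IMes)(PCy3)Cl2Ru=CHPh in CH2Cl2/13 at rt should act only on the allyl group, since the 1,1-dimethylallyl olefin is too hindered, and should give ethyl 3-[5-formyl-3-(methoxymethoxy)-4-(2-methylbut-3-en-2-yloxy)-2-(3-methylbut-2-en-1-yl)phenyl]propanoate F1. Wittig methylenation as in step 8 should then give ethyl 3-[5-ethenyl-3-(methoxymethoxy)-4-(2-methylbut-3-en-2-yloxy)-2-(3-methylbut-2-en-1-yl)phenyl]propanoate F2. Ring-closing metathesis alone, with the same catalyst in dilute CH2Cl2 at 40 °C, closes the pyran ring and the route is rejoined at 15.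

Step 7. Hydrogen uptake may not stop cleanly at the alkene, so the allyl group may be saturated or its double bond may migrate on the palladium surface. The fallback avoids the alkyne altogether and sets out from phenol 8. 2-Methylbut-3-en-2-ol is converted with n-BuLi and Boc2O in THF into tert-butyl 2-methylbut-3-en-2-yl carbonate F3. Treating 8 with F3 and Pd(PPh3)4, a zerovalent palladium complex, in THF at 0 °C is a decarboxylative Tsuji–Trost O-allylation in which the phenoxide attacks the more substituted terminus of the 1,1-dimethylallyl palladium species under kinetic control. It should give the tertiary ether directly, and the route is rejoined at 11.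

Step 5. The free phenol may consume the zinc reagent by protonolysis, oxidative addition at the electron-rich, ortho-flanked bromide may be sluggish, and palladium hydride may move the allyl double bond during a slow coupling. The fallback masks the phenol for the coupling and sets out from 6. NaH and MOMCl in DMF should give 5-bromo-2,3-bis(methoxymethoxy)-4-(prop-2-en-1-yl)benzaldehyde F4. Negishi coupling with 7 under the conditions of step 5, now with only a slight excess of 7, should give ethyl 3-[5-formyl-3,4-bis(methoxymethoxy)-2-(prop-2-en-1-yl)phenyl]propanoate F5. Brief treatment with dilute HCl in MeOH at 0 °C should remove selectively the MOM group next to the formyl group, whose cleavage is assisted by hydrogen bonding to the carbonyl, and the route is rejoined at 8.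

Further compounds
F1 | step 9 | ethyl 3-[5-formyl-3-(methoxymethoxy)-4-(2-methylbut-3-en-2-yloxy)-2-(3-methylbut-2-en-1-yl)phenyl]propanoate | CC(C)=CCc1c(CCC(=O)OCC)cc(C=O)c(OC(C)(C)C=C)c1OCOC
F2 | step 9 | ethyl 3-[5-ethenyl-3-(methoxymethoxy)-4-(2-methylbut-3-en-2-yloxy)-2-(3-methylbut-2-en-1-yl)phenyl]propanoate | CC(C)=CCc1c(CCC(=O)OCC)cc(C=C)c(OC(C)(C)C=C)c1OCOC
F3 | step 7 | tert-butyl 2-methylbut-3-en-2-yl carbonate | C=CC(C)(C)OC(=O)OC(C)(C)C
F4 | step 5 | 5-bromo-2,3-bis(methoxymethoxy)-4-(prop-2-en-1-yl)benzaldehyde | C=CCc1c(Br)cc(C=O)c(OCOC)c1OCOC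
F5 | step 5 | ethyl 3-[5-formyl-3,4-bis(methoxymethoxy)-2-(prop-2-en-1-yl)phenyl]propanoate | C=CCc1c(CCC(=O)OCC)cc(C=O)c(OCOC)c1OCOC
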